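**Plan**

- Ring letters: A is the ring whose OH is para to a diaryl ether oxygen. B is the ring whose OH is ortho to the other ether oxygen. C is the para-phenylene and D the meta-phenylene.
- Cuts, in retrosynthetic order: both O–CH3 protecting bonds come first. Next is the bond from the ring A carbon ortho to the A–O–D oxygen to the adjoining CH2 of the A–B bridge, which opens the 18-membered ring. Then comes the central carbon–carbon bond of the C–D bridge (as C=C), and last the ring A carbon–O(D) and ring C carbon–O(B) ether bonds.
- Enabling feature: the bridge-bearing carbon of ring A lies ortho to the ether oxygen and meta to the OH. A nitro group placed there first activates the neighbouring fluoride for ether formation and is later exchanged for iodine. The CH2CH2 bridge on ring B, para to the ring B OH, is a dihydrocinnamic acid side chain less CO2.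
- Forward order: the B–O–C and A–O–D ethers are made separately and joined by Wittig olefination. One hydrogenation then serves both C=C and NO2. This is followed by NH2 to I and ester to redox-active ester.
- The macrocycle is closed last by a nickel-electrocatalytic decarboxylative aryl–alkyl coupling of two electrophilic carbons. Double O-demethylation follows.
- Stereochemistry: the target has no stereocentre. The only stereo-element on the way, the stilbene geometry, is erased by hydrogenation.

Key step: step 10

Assumption: the target SMILES has no stereodescriptor, so the macrocycle is treated as conformationally mobile and no planar or axial chirality is addressed.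

**Step 1**
Reactants: 1 3-(3-hydroxy-4-methoxyphenyl)propanoic acid
Product: 2 methyl 3-(3-hydroxy-4-methoxyphenyl)propanoate
Conditions: MeOH, cat. H2SO4, reflux
Reagents that add atoms: methanol, CO
Why: Fischer esterification masks the acid for the base-mediated steps that follow and leaves the phenol untouched.

**Step 2**
Reactants: 2 methyl 3-(3-hydroxy-4-methoxyphenyl)propanoate; 3 4-fluorobenzaldehyde
Product: 4 methyl 3-[3-(4-formylphenoxy)-4-methoxyphenyl]propanoate
Conditions: K2CO3, DMF, 120 °C
Reagents that add atoms: none
Why: Nucleophilic aromatic substitution (addition–elimination), in which the para-formyl group activates the fluoride towards the phenoxide of 2, a standard entry to the B–O–C ether of bis(bibenzyl)s.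

**Step 3**
Reactants: 5 4-fluoro-3-nitroanisole; 6 3-hydroxybenzyl alcohol
Product: 7 [3-(4-methoxy-2-nitrophenoxy)phenyl]methanol
Conditions: K2CO3, DMF, 100 °C
Reagents that add atoms: none
Why: Nucleophilic aromatic substitution driven by the ortho-nitro group; carbonate deprotonates only the phenol of 6, so the benzylic OH stays free, and the nitro group marks the ring A carbon that will later carry iodine.

**Step 4**
Reactants: 7 [3-(4-methoxy-2-nitrophenoxy)phenyl]methanol
Product: 8 [3-(4-methoxy-2-nitrophenoxy)benzyl]triphenylphosphonium bromide
Conditions: PPh3·HBr, MeCN, reflux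
Reagents that add atoms: triphenylphosphine hydrobromide, [Br-].c1ccc(cc1)[PH+](c1ccccc1)c1ccccc1
Why: Direct phosphonium salt formation from a benzylic alcohol, in which the acid-activated benzylic carbon–oxygen bond is displaced by triphenylphosphine (nucleophilic substitution).

**Step 5**
Reactants: 8 [3-(4-methoxy-2-nitrophenoxy)benzyl]triphenylphosphonium bromide; 4 methyl 3-[3-(4-formylphenoxy)-4-methoxyphenyl]propanoate
Product: 9 methyl 3-[4-methoxy-3-(4-{2-[3-(4-methoxy-2-nitrophenoxy)phenyl]ethenyl}phenoxy)phenyl]propanoate (E/Z mixture)
Conditions: K2CO3, cat. 18-crown-6, CH2Cl2, reflux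
Reagents that add atoms: none
Why: Wittig olefination of a semi-stabilised benzylic phosphonium salt under solid–liquid phase-transfer conditions that spare the methyl ester; the alkene geometry does not matter because it is removed in step 6.

**Step 6**
Reactants: 9 nitro stilbene ester (E/Z mixture)
Product: 10 methyl 3-[3-(4-{2-[3-(2-amino-4-methoxyphenoxy)phenyl]ethyl}phenoxy)-4-methoxyphenyl]propanoate
Conditions: H2 (1 atm), 10% Pd/C, EtOAc/MeOH, rt
Reagents that add atoms: none
Why: Catalytic hydrogenation saturates the stilbene and reduces the nitro group to the aniline in one operation, while diaryl ethers, methyl ethers and the ester are inert.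

**Step 7**
Reactants: 10 methyl 3-[3-(4-{2-[3-(2-amino-4-methoxyphenoxy)phenyl]ethyl}phenoxy)-4-methoxyphenyl]propanoate
Product: 12 methyl 3-[3-(4-{2-[3-(2-iodo-4-methoxyphenoxy)phenyl]ethyl}phenoxy)-4-methoxyphenyl]propanoate, via arenediazonium tosylate 11 (not isolated)
Conditions: p-TsOH·H2O, NaNO2, KI, MeCN/H2O, 10 °C to rt
Reagents that add atoms: potassium iodide, [K+].[I-]; sodium nitrite, [Na+].[O-]N=O (nitrogen of 11 only); p-toluenesulfonic acid, Cc1ccc(cc1)S(=O)(=O)O (counter-ion of 11 only)
Why: Sandmeyer-type diazotisation–iodination, well precedented for turning 2-aryloxyanilines into 2-iodo diaryl ethers because iodine transfer to the aryl radical should outrun its attack on the neighbouring ring.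

**Step 8**
Reactants: 12 iodo methyl ester
Product: 13 3-[3-(4-{2-[3-(2-iodo-4-methoxyphenoxy)phenyl]ethyl}phenoxy)-4-methoxyphenyl]propanoic acid
Conditions: LiOH, THF/H2O, rt; then 1 M HCl
Reagents that add atoms: lithium hydroxide, [Li+].[OH-]
Why: Saponification by acyl–oxygen cleavage, to which the aryl iodide and all ethers are inert.

**Step 9**
Reactants: 13 iodo acid
Product: 14 1,3-dioxoisoindolin-2-yl 3-[3-(4-{2-[3-(2-iodo-4-methoxyphenoxy)phenyl]ethyl}phenoxy)-4-methoxyphenyl]propanoate
Conditions: N-hydroxyphthalimide, N,N′-diisopropylcarbodiimide, cat. DMAP, CH2Cl2, rt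
Reagents that add atoms: N-hydroxyphthalimide, O=C1c2ccccc2C(=O)N1O
Why: Carbodiimide (Steglich-type) esterification gives the redox-active ester, the one-electron trigger for the side chain.

**Step 10**
Reactants: 14 iodo redox-active ester
Product: 15 di-O-methyl dihydroptychantol A (the macrocycle with both phenols as methyl ethers)
Conditions: NiCl2·6H2O (20 mol %), 2,2′-bipyridine (20 mol %), AgNO3 (0.3 equiv), LiCl, NMP, undivided cell, Mg anode / reticulated vitreous carbon cathode, constant current matched to the feed (about 3 F/mol), rt; 14 added by syringe pump (final about 0.002 mol/L); aq. NH4Cl work-up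
Reagents that add atoms: none
Why: Proposed new method: cathodically generated zerovalent nickel–bipyridine inserts into the carbon–iodine bond of ring A, single-electron transfer (from monovalent nickel or the silver-coated cathode) to the phthalimide ester of the same molecule breaks the N–O bond and expels CO2 to leave the primary 2-(ring B)ethyl radical, this radical is captured by the divalent arylnickel centre, and reductive elimination from the trivalent aryl(alkyl)nickel forms the ring A–CH2 bond while the Mg anode supplies the two electrons. The closest known reaction type is the intermolecular silver-assisted nickel-electrocatalytic decarboxylative arylation of N-hydroxyphthalimide esters with aryl iodides, a cross-electrophile coupling in which hydrocinnamic esters and ortho-substituted iodoarenes are competent partners; what is new is its use end to end within one chain to close a cyclophane, with B-alkyl Suzuki–Miyaura and Nozaki–Hiyama–Kishi macrocyclisations as the nearest metal-templated models. One ring is closed, the 18-membered macrocycle (shortest path through rings A to D), head to tail through a 19-membered nickelacycle that contracts on reductive elimination, so no exo or endo descriptor applies. No stereocentre is formed. The step needs cross- over homo-coupling, secured by the orthogonal activation of the two electrophilic carbons (two-electron insertion at the sp2 carbon, one-electron fragmentation at the ester), and ring closure over oligomerisation, hydrogen abstraction and β-hydride loss, favoured by slow feed into a full catalyst charge, by the absence of any O–H or N–H bond in 14, and by the ortho (ring A) and meta (rings B and D) hinges that fold the chain so that its ends lie near each other.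

**Step 11**
Reactants: 15 di-O-methyl dihydroptychantol A
Product: 16 dihydroptychantol A
Conditions: BBr3, CH2Cl2, −78 °C to rt; then H2O
Reagents that add atoms: none
Why: Lewis-acid aryl methyl ether cleavage, in which bromide attacks only the O–CH3 carbons; the diaryl ethers offer no sp3 carbon and survive.

**Compound list**

1 | 3-(3-hydroxy-4-methoxyphenyl)propanoic acid | COc1ccc(CCC(=O)O)cc1O | starting material
2 | methyl 3-(3-hydroxy-4-methoxyphenyl)propanoate | COC(=O)CCc1ccc(OC)c(O)c1 | intermediate
3 | 4-fluorobenzaldehyde | O=Cc1ccc(F)cc1 | starting material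
4 | methyl 3-[3-(4-formylphenoxy)-4-methoxyphenyl]propanoate | COC(=O)CCc1ccc(OC)c(Oc2ccc(C=O)cc2)c1 | intermediate
5 | 4-fluoro-3-nitroanisole | COc1ccc(F)c([N+](=O)[O-])c1 | starting material
6 | 3-hydroxybenzyl alcohol | OCc1cccc(O)c1 | starting material
7 | [3-(4-methoxy-2-nitrophenoxy)phenyl]methanol | COc1ccc(Oc2cccc(CO)c2)c([N+](=O)[O-])c1 | intermediate
8 | [3-(4-methoxy-2-nitrophenoxy)benzyl]triphenylphosphonium bromide | COc1ccc(Oc2cccc(C[P+](c3ccccc3)(c3ccccc3)c3ccccc3)c2)c([N+](=O)[O-])c1.[Br-] | intermediate
9 | nitro stilbene ester (E/Z mixture, geometry not defined) | COC(=O)CCc1ccc(OC)c(Oc2ccc(C=Cc3cccc(Oc4ccc(OC)cc4[N+](=O)[O-])c3)cc2)c1 | intermediate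
10 | amino bibenzyl ester | COC(=O)CCc1ccc(OC)c(Oc2ccc(CCc3cccc(Oc4ccc(OC)cc4N)c3)cc2)c1 | intermediate
11 | arenediazonium tosylate of 10 (not isolated) | COC(=O)CCc1ccc(OC)c(Oc2ccc(CCc3cccc(Oc4ccc(OC)cc4[N+]#N)c3)cc2)c1.Cc1ccc(cc1)S(=O)(=O)[O-] | intermediate
12 | iodo methyl ester | COC(=O)CCc1ccc(OC)c(Oc2ccc(CCc3cccc(Oc4ccc(OC)cc4I)c3)cc2)c1 | intermediate
13 | iodo acid | OC(=O)CCc1ccc(OC)c(Oc2ccc(CCc3cccc(Oc4ccc(OC)cc4I)c3)cc2)c1 | intermediate
14 | iodo N-hydroxyphthalimide ester | O=C(CCc1ccc(OC)c(Oc2ccc(CCc3cccc(Oc4ccc(OC)cc4I)c3)cc2)c1)ON1C(=O)c2ccccc2C1=O | intermediate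
15 | di-O-methyl dihydroptychantol A | COc1ccc2c(c1)CCc1ccc(OC)c(c1)Oc1ccc(cc1)CCc1cccc(c1)O2 | intermediate
16 | dihydroptychantol A | Oc1ccc2c(c1)CCc1ccc(O)c(c1)Oc1ccc(cc1)CCc1cccc(c1)O2 | target

Total step count: 11. Longest linear sequence: 9 (steps 1, 2, 5–11, or equally steps 3, 4, 5–11).

**Steps most likely to fail**

Step 10. The chain ends may couple between molecules rather than within one. The primary radical may also abstract hydrogen or be lost by β-hydride elimination at nickel, and the arylnickel may be protonated before the radical arrives.

The fallback uses known chemistry, sets out from acid 13 and comes back at 15.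
- Kochi oxidative decarboxylation (Pb(OAc)4, cat. Cu(OAc)2, pyridine, benzene, 80 °C) should give the iodo styrene F1.
- Hydroboration with 9-BBN-H (THF, rt) should give the B-alkyl-9-borabicyclononane F2, which is not isolated.
- F2 is closed by B-alkyl Suzuki–Miyaura macrocyclisation (PdCl2(dppf), AsPh3, Cs2CO3, DMF/THF/H2O, slow addition) to give 15.

Step 7. The transient aryl radical may cyclise onto ring D. The diazonium group may instead be solvolysed or lost reductively before iodine is delivered.

The fallback avoids diazonium chemistry by carrying iodine from the start. It sets out from aldehyde 4, with a new A–D partner built from purchased 4-methoxyphenol, and comes back at 12.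
- Iodination ortho to the hydroxyl (NIS, cat. p-TsOH, MeCN, rt) should give 2-iodo-4-methoxyphenol F3.
- Chan–Lam coupling with purchased 3-(hydroxymethyl)phenylboronic acid (Cu(OAc)2, pyridine, 4 Å sieves, CH2Cl2, air, rt) should give [3-(2-iodo-4-methoxyphenoxy)phenyl]methanol F4.
- PPh3·HBr (MeCN, reflux) should give the iodo phosphonium bromide F5.
- Wittig olefination with 4 (K2CO3, 18-crown-6, CH2Cl2, reflux) should give the iodo stilbene ester F6.
- Diimide reduction (p-toluenesulfonyl hydrazide, NaOAc, THF/H2O, reflux) spares the carbon–iodine bond and should give 12.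

Step 3. Addition–elimination may be slow because the para-methoxy group feeds electron density into the carbon that bears fluorine. At the temperature then needed, arylation at the benzylic hydroxyl may compete.

The fallback sets out from 5 and comes back at 7.
- Purchased 3-hydroxybenzaldehyde replaces 6, so no second hydroxyl is present and harsher conditions are allowed (K2CO3, DMF, 130 °C). This should give 3-(4-methoxy-2-nitrophenoxy)benzaldehyde F7.
- F7 is reduced chemoselectively (NaBH4, MeOH, 0 °C) to 7.

**Further compounds**

F1 | step 10 | 4-{2-[3-(2-iodo-4-methoxyphenoxy)phenyl]ethyl}phenyl 5-ethenyl-2-methoxyphenyl ether (iodo styrene) | C=Cc1ccc(OC)c(Oc2ccc(CCc3cccc(Oc4ccc(OC)cc4I)c3)cc2)c1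
F2 | step 10 | B-alkyl-9-borabicyclo[3.3.1]nonane from F1 (boron on the terminal carbon) | COc1ccc(CCB2C3CCCC2CCC3)cc1Oc1ccc(CCc2cccc(Oc3ccc(OC)cc3I)c2)cc1
F3 | step 7 | 2-iodo-4-methoxyphenol | COc1ccc(O)c(I)c1
F4 | step 7 | [3-(2-iodo-4-methoxyphenoxy)phenyl]methanol | COc1ccc(Oc2cccc(CO)c2)c(I)c1
F5 | step 7 | [3-(2-iodo-4-methoxyphenoxy)benzyl]triphenylphosphonium bromide | COc1ccc(Oc2cccc(C[P+](c3ccccc3)(c3ccccc3)c3ccccc3)c2)c(I)c1.[Br-]
F6 | step 7 | iodo stilbene ester (E/Z mixture) | COC(=O)CCc1ccc(OC)c(Oc2ccc(C=Cc3cccc(Oc4ccc(OC)cc4I)c3)cc2)c1
F7 | step 3 | 3-(4-methoxy-2-nitrophenoxy)benzaldehyde | COc1ccc(Oc2cccc(C=O)c2)c([N+](=O)[O-])c1
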